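**Overview**

Core numbering: bicyclo[3.3.1]nonane C1 (benzoyl) to C9; C10 is the CH2 on C7, C11 the cyclopentane CH on C3. The route rests on cutting C10–C11, the two-carbon bridge that turns the bicyclic 2,4,9-trione into the homoadamantane. The precursor is a 7-methylidene bicycle whose C3 is already the spiro carbon of the cyclopentane, with C11 bearing H and SPh and held over C7 by the chair–chair core. Chlorination at sulfur gives a thionium ion at C11; the exocyclic alkene attacks it through C10 and closes both seven-membered rings at once. Sulfur then leaves as a radical, so hydrogen reaches C11 from the open face.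

Key step: step 9

Assumption: 1, 4 and 8 are bought; the Effenberger cyclisation is run on racemic material, the enantiomers of 7 are separated on a chiral phase, and every later stereocentre is relayed from the bicycle.

**Route**

Step 1
Reactants: 1 7,7-dimethyl-1,4-dioxaspiro[4.5]decan-8-one
Product: 2 7,7-dimethyl-8-methylidene-1,4-dioxaspiro[4.5]decane
Conditions: Ph3PCH3Br, KOt-Bu, toluene, 90 °C
Reagents that add atoms: methyltriphenylphosphonium bromide, C[P+](c1ccccc1)(c1ccccc1)c1ccccc1.[Br-]
Why: Wittig methylenation; the ketone is hindered by the neighbouring gem-dimethyl carbon, but the unstabilised ylide in hot toluene should still convert it, and no stereocentre is formed.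

Step 2
Reactants: 2 7,7-dimethyl-8-methylidene-1,4-dioxaspiro[4.5]decane
Product: 3 3,3-dimethyl-4-methylidenecyclohexan-1-one
Conditions: PPTS (cat.), acetone/H2O 10:1, 50 °C
Reagents that add atoms: water, O
Why: Acid-catalysed acetal hydrolysis; the weak acid should free the ketone without protonating the 1,1-disubstituted alkene.

Step 3
Reactants: 3 3,3-dimethyl-4-methylidenecyclohexan-1-one; 4 geranyl bromide
Product: 5 rac-2-geranyl-5,5-dimethyl-4-methylidenecyclohexan-1-one
Conditions: lithium diisopropylamide (LDA), THF, −78 °C; then 4, DMPU, −78 to 0 °C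
Reagents that add atoms: none
Why: Kinetic enolate alkylation; LDA should remove a proton from the CH2 remote from the gem-dimethyl carbon and the enolate displaces the allylic bromide (SN2), giving a racemic centre that is erased in step 4.

Step 4
Reactants: 5 rac-2-geranyl-5,5-dimethyl-4-methylidenecyclohexan-1-one
Product: 6 tert-butyldimethylsilyl enol ether of 5 (the more substituted isomer is drawn; its regioisomer converges in step 5)
Conditions: t-BuMe2SiOTf, Et3N, CH2Cl2, 0 °C to rt
Reagents that add atoms: tert-butyldimethylsilyl trifluoromethanesulfonate, CC(C)(C)[Si](C)(C)OS(=O)(=O)C(F)(F)F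
Why: Silyl enol ether formation by soft enolisation and O-silylation, which supplies the neutral enol equivalent needed for the acylation in step 5.

Step 5
Reactants: 6 tert-butyldimethylsilyl enol ether of 5
Product: 7 (1S,5R)-5-geranyl-8,8-dimethyl-7-methylidenebicyclo[3.3.1]nonane-2,4,9-trione (core numbering of the overview; enolised between C2 and C4)
Conditions: ClCOCH2COCl, Et2O, −20 °C to rt; then aq KOH, BnEt3NCl; acidify; preparative SFC on an amylose-based chiral phase
Reagents that add atoms: malonyl dichloride, O=C(Cl)CC(=O)Cl
Why: Effenberger cyclisation, a double C-acylation of both α-carbons of the enol ether by malonyl dichloride; the three-carbon bridge can only span one face of the ring, so C1 and C5 are set relative to each other, and the racemate is split on the chiral phase into the enantiomer carried on.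

Step 6
Reactants: 8 ethyl 4-bromo-2,2-dimethylbutanoate
Product: 9 4-bromo-2,2-dimethylbutanal
Conditions: i-Bu2AlH, CH2Cl2, −78 °C; Rochelle salt work-up
Reagents that add atoms: none
Why: Partial reduction of an ester with diisobutylaluminium hydride; the tetrahedral aluminium acetal of this neopentyl ester should survive at −78 °C and release the aldehyde only on work-up.

Step 7
Reactants: 7 bicyclic trione; 9 4-bromo-2,2-dimethylbutanal
Product: 11 spiro sulfide (C3 of 7 is the spiro carbon of a 3,3-dimethyl-2-(phenylsulfanyl)cyclopentane whose CH–S carbon C11 lies on the C7 face; both C11 epimers), via thio-Michael adduct 10 (not isolated)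
Conditions: PhSH, L-proline (20 mol %), CH2Cl2, rt; then Cs2CO3, DMF, rt
Reagents that add atoms: thiophenol, Sc1ccccc1
Why: Knoevenagel condensation and thia-Michael trapping of the alkylidene dione, then intramolecular 5-exo-tet C-alkylation of the 2-substituted 1,3-dione enolate (Michael-initiated ring closure); the CH2Br arm should attack the enolate face turned away from the C7 methylidene bridge, which places C11 on the C7 side of the new C3 centre.

Step 8
Reactants: 11 spiro sulfide
Product: 12 1-benzoyl spiro sulfide (benzoyl on the C1 bridgehead, configuration held by the bicycle)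
Conditions: lithium 2,2,6,6-tetramethylpiperidide (LiTMP), THF, −78 °C; then PhCOCl, −78 to −40 °C
Reagents that add atoms: benzoyl chloride, O=C(Cl)c1ccccc1
Why: Bridgehead lithiation and acylation; C1–H between the C2 and C9 carbonyls is the only acidic proton left once C3 is quaternary, and the bridgehead carbanion can only be acylated on carbon with retention.

Step 9
Reactants: 12 1-benzoyl spiro sulfide
Product: 14 chloro cage sulfide (target skeleton with Cl on C7 and SPh on C11; both C11 epimers), via alpha-chloro sulfide 13 (not isolated)
Conditions: N-chlorosuccinimide, CH2Cl2, 0 °C; then ZnCl2 (20 mol %, in Et2O), −40 to 0 °C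
Reagents that add atoms: N-chlorosuccinimide, O=C1CCC(=O)N1Cl
Why: N-Chlorosuccinimide chlorinates sulfur and the chlorosulfonium salt collapses to the α-chloro sulfide 13, which ZnCl2 ionises to the thionium ion at C11; the C7 methylidene, held under C11 by the chair–chair bicycle, attacks through its CH2 terminus C10 and the tertiary C7 cation takes up chloride. The closest known reaction type is the Pummerer-type thionium ion–alkene cyclisation of α-chloro sulfides, run here across the ring as in the π-route from 7-methylidenebicyclo[3.3.1]nonanes to homoadamantanes. One bond closes both seven-membered rings (C3–C4–C5–C6–C7–C10–C11 and C3–C2–C1–C8–C7–C10–C11), each in the 7-endo-trig mode with respect to the alkene. C7 is fixed by the cage, since C10 must sit on the C3 face and chloride can only enter from outside; C11 forms as a pair of sulfide epimers that converge in step 10. The step needs attack at C10 and not at C7, which the tertiary over primary cation secures, and it needs a thionium ion that cannot eliminate, which the quaternary neighbours C3 and C12 secure. The geranyl alkenes sit on the outer face of C5, far from C11, and a catalytic amount of a mild Lewis acid should leave them untouched.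

Step 10
Reactants: 14 chloro cage sulfide
Product: 15 target CNP0168637.1
Conditions: n-Bu3SnH (5 equiv), AIBN, toluene, 110 °C
Reagents that add atoms: none
Why: Radical chain reduction with tributyltin hydride removes chlorine from C7 and the strained tertiary C–S bond at C11; the C7 radical can take hydrogen only on the outer face, and the planar C11 radical is shielded on one face by the C8 methyl that points toward C10, so hydrogen should arrive from the C6 side and set the (11R) centre.

**Compound list**

1 | 7,7-dimethyl-1,4-dioxaspiro[4.5]decan-8-one | CC1(C)CC2(CCC1=O)OCCO2 | starting material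
2 | 7,7-dimethyl-8-methylidene-1,4-dioxaspiro[4.5]decane | C=C1CCC2(CC1(C)C)OCCO2 | intermediate
3 | 3,3-dimethyl-4-methylidenecyclohexan-1-one | C=C1CCC(=O)CC1(C)C | intermediate
4 | geranyl bromide, (2E)-1-bromo-3,7-dimethylocta-2,6-diene | CC(C)=CCC/C(C)=C/CBr | starting material
5 | rac-2-[(2E)-3,7-dimethylocta-2,6-dien-1-yl]-5,5-dimethyl-4-methylidenecyclohexan-1-one | CC(C)=CCC/C(C)=C/CC1CC(=C)C(C)(C)CC1=O | intermediate
6 | tert-butyl({2-[(2E)-3,7-dimethylocta-2,6-dien-1-yl]-5,5-dimethyl-4-methylidenecyclohex-1-en-1-yl}oxy)dimethylsilane | CC(C)=CCC/C(C)=C/CC1=C(O[Si](C)(C)C(C)(C)C)CC(C)(C)C(=C)C1 | intermediate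
7 | (1S,5R)-5-[(2E)-3,7-dimethylocta-2,6-dien-1-yl]-8,8-dimethyl-7-methylidenebicyclo[3.3.1]nonane-2,4,9-trione (triketo form drawn) | CC(C)=CCC/C(C)=C/C[C@@]12CC(=C)C(C)(C)[C@H](C2=O)C(=O)CC1=O | intermediate
8 | ethyl 4-bromo-2,2-dimethylbutanoate | CCOC(=O)C(C)(C)CCBr | starting material
9 | 4-bromo-2,2-dimethylbutanal | O=CC(C)(C)CCBr | intermediate
10 | thio-Michael adduct: 7 carrying a 4-bromo-2,2-dimethyl-1-(phenylsulfanyl)butyl group on C3 (epimers, keto form drawn) | CC(C)=CCC/C(C)=C/C[C@@]12CC(=C)C(C)(C)[C@H](C2=O)C(=O)C(C(Sc3ccccc3)C(C)(C)CCBr)C1=O | intermediate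
11 | spiro sulfide: 5-geranyl-3',3',8,8-tetramethyl-7-methylidene-2'-(phenylsulfanyl)spiro[bicyclo[3.3.1]nonane-3,1'-cyclopentane]-2,4,9-trione, bridgeheads as in 7, C2' (= C11) on the C7 face of the spiro carbon, both C11 epimers | CC(C)=CCC/C(C)=C/C[C@@]12CC(=C)C(C)(C)[C@H](C2=O)C(=O)[C@]3(CCC(C)(C)C3Sc4ccccc4)C1=O | intermediate
12 | 1-benzoyl spiro sulfide: 11 with benzoyl on the C1 bridgehead | CC(C)=CCC/C(C)=C/C[C@@]12CC(=C)C(C)(C)[C@](C(=O)c5ccccc5)(C2=O)C(=O)[C@]3(CCC(C)(C)C3Sc4ccccc4)C1=O | intermediate
13 | alpha-chloro sulfide: 12 with chlorine in place of H on C11 | CC(C)=CCC/C(C)=C/C[C@@]12CC(=C)C(C)(C)[C@](C(=O)c5ccccc5)(C2=O)C(=O)[C@]3(CCC(C)(C)C3(Cl)Sc4ccccc4)C1=O | intermediate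
14 | chloro cage sulfide: the target cage with Cl on C7 (outer face) and SPh on C11, both C11 epimers | CC(C)=CCC/C(C)=C/C[C@@]12C[C@@]3(Cl)CC4(Sc5ccccc5)C(C)(C)CC[C@]4(C1=O)C(=O)[C@@](C(=O)c1ccccc1)(C2=O)C3(C)C | intermediate
15 | target CNP0168637.1, (11R)-configured homoadamantane trione with fused 3,3-dimethylcyclopentane, C1 benzoyl and C5 geranyl | CC(C)=CCC/C(C)=C/C[C@@]12C[C@H]3C[C@@H]4C(C)(C)CC[C@]4(C1=O)C(=O)[C@@](C(=O)c1ccccc1)(C2=O)C3(C)C | target

**Step count and risks**

Total step count: 10. Longest linear sequence: 9 (steps 1, 2, 3, 4, 5, 7, 8, 9, 10).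

Step 9. The thionium ion may be recaptured by chloride faster than the alkene reaches it if the trione ring prefers the boat form that swings C11 away from C7, or the Lewis acid may start cation–olefin chemistry in the geranyl chain. The fallback sets out from 12 and closes the ring by a radical instead of a cation. Chlorination with N-chlorosuccinimide gives 13 as before; slow addition of n-Bu3SnH and AIBN in benzene at 80 °C then makes the α-sulfanyl radical at C11, which should add 7-endo to the methylidene and, after hydrogen transfer to C7, give the cage sulfide F1. More n-Bu3SnH in toluene at 110 °C cleaves the C–S bond, and the route comes back at 15.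

Step 8. Deprotonation next to the gem-dimethyl carbon may be slow, and the hindered bridgehead carbanion may be captured poorly by benzoyl chloride or add to a ketone of a second molecule. The fallback sets out from 11 and uses a small electrophile first. LiTMP followed by I2 should give the bridgehead iodide F2; iodine–magnesium exchange with i-PrMgCl·LiCl at −78 °C and addition to benzaldehyde gives the carbinol F3; Dess–Martin periodinane oxidises it, and the route comes back at 12.

Step 7. Condensation with the neopentyl aldehyde may be slow, thiolate may displace the primary bromide before C-alkylation, or the enolate may alkylate on oxygen. The fallback sets out from 7 and builds the C3–C11 bond with an organolithium. Me3SiCHN2 in methanol/toluene gives the methyl enol ether F4 (either regioisomer serves); LiTMP lithiates the vinylic C3–H and addition to 9 gives the carbinol F5; BF3·OEt2 (cat.) and PhSH exchange OH for SPh through the vinylogous oxocarbenium ion and give F6; LiCl in DMSO at 100 °C removes the O-methyl group and the freed dione enolate closes the cyclopentane, so the route comes back at 11.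

Further compounds
F1 | step 9 | cage sulfide: 14 with H in place of Cl on C7 | CC(C)=CCC/C(C)=C/C[C@@]12C[C@H]3CC4(Sc5ccccc5)C(C)(C)CC[C@]4(C1=O)C(=O)[C@@](C(=O)c1ccccc1)(C2=O)C3(C)C
F2 | step 8 | bridgehead iodide: 11 with iodine on C1 | CC(C)=CCC/C(C)=C/C[C@@]12CC(=C)C(C)(C)[C@](I)(C2=O)C(=O)[C@]3(CCC(C)(C)C3Sc4ccccc4)C1=O
F3 | step 8 | bridgehead carbinol: 11 with hydroxy(phenyl)methyl on C1 | CC(C)=CCC/C(C)=C/C[C@@]12CC(=C)C(C)(C)[C@](C(O)c5ccccc5)(C2=O)C(=O)[C@]3(CCC(C)(C)C3Sc4ccccc4)C1=O
F4 | step 7 | methyl enol ether of 7 (4-methoxy-3-en-2-one isomer drawn) | CC(C)=CCC/C(C)=C/C[C@@]12CC(=C)C(C)(C)[C@H](C2=O)C(=O)C=C1OC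
F5 | step 7 | C3 carbinol: F4 with 4-bromo-1-hydroxy-2,2-dimethylbutyl on C3 | CC(C)=CCC/C(C)=C/C[C@@]12CC(=C)C(C)(C)[C@H](C2=O)C(=O)C(C(O)C(C)(C)CCBr)=C1OC
F6 | step 7 | C3 sulfide: F4 with 4-bromo-2,2-dimethyl-1-(phenylsulfanyl)butyl on C3 | CC(C)=CCC/C(C)=C/C[C@@]12CC(=C)C(C)(C)[C@H](C2=O)C(=O)C(C(Sc3ccccc3)C(C)(C)CCBr)=C1OC
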